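The whole route hangs on disconnecting the C3'–C4' bond of the N1-bound (E)-dodec-2-enoyl chain, so that the complete chiral 3-acetyltetramic acid ring (N1, C2 to C5, C5 from D-leucine) is built first and the lipid tail is attached in the last step. The key step, a palladium-catalysed Negishi coupling, joins nonylzinc iodide to the N1-[(E)-3-iodoacryloyl] derivative of (R)-3-acetyl-5-isobutyltetramic acid and delivers the unprotected natural product in one operation. It exploits C3', the β-carbon of the exocyclic N1-enoyl imide: its C3'–I bond is a vinylogous acyl iodide, so oxidative addition is fast and stereoretentive, and the E-geometry of C2'=C3' is brought in ready-made from (E)-3-iodoacrylic acid.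

Key step: step 5

Remark on the chemistry: the 3-acyltetramic acids are drawn throughout as the C4-enol tautomer used in the target structure.
Remark on the chemistry: (E)-3-iodoacrylic acid is taken as a purchasable compound.
Remark on the chemistry: in the difluoroboron chelates of the fallbacks, boron is drawn bridging O4 and the acetyl oxygen.

Step 1
Reactants: 1 methyl D-leucinate hydrochloride
Product: 2 methyl N-(3-oxobutanoyl)-D-leucinate [methyl (2R)-4-methyl-2-(3-oxobutanamido)pentanoate]
Conditions: 2,2,6-trimethyl-4H-1,3-dioxin-4-one (1.2 equiv), Et3N (1.05 equiv), toluene, 110 °C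
Reagents that add atoms: 2,2,6-trimethyl-4H-1,3-dioxin-4-one, CC1=CC(=O)OC(C)(C)O1
Why: Thermal retro-hetero-Diels–Alder cleavage of the dioxinone releases acetylketene, which the amine freed by Et3N traps at once to give the β-ketoamide (acetoacetylation by an acylketene), and the stereocentre of D-leucine takes no part.

Step 2
Reactants: 2 methyl N-(3-oxobutanoyl)-D-leucinate
Product: 3 (R)-3-acetyl-5-isobutyltetramic acid [(5R)-3-acetyl-4-hydroxy-5-(2-methylpropyl)-1,5-dihydro-2H-pyrrol-2-one]
Conditions: KOt-Bu (2.2 equiv), t-BuOH/THF, 25 °C, 20 min; then 1 M HCl, 0 °C
Reagents that add atoms: none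
Why: Lacey–Dieckmann cyclisation, in which the enolate of the acetoacetamide CH2 attacks the methyl ester (5-exo-trig) and loss of methoxide gives the delocalised tricarbonyl enolate whose negative charge shields C5–H, so that a short contact with a hindered alkoxide at 25 °C should leave the C5 configuration from D-leucine intact.

Step 3
Reactants: 4 (E)-3-iodoacrylic acid [(2E)-3-iodoprop-2-enoic acid]
Product: 5 (E)-3-iodoacryloyl chloride
Conditions: (COCl)2 (1.2 equiv), DMF (cat.), CH2Cl2, 0 °C to rt; volatiles removed, used crude
Reagents that add atoms: oxalyl chloride, O=C(Cl)C(=O)Cl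
Why: DMF-catalysed acid chloride formation through the Vilsmeier chloroiminium salt is mild and leaves only gases, and the thermodynamically favoured E-alkene should be retained.

Step 4
Reactants: 3 (R)-3-acetyl-5-isobutyltetramic acid; 5 (E)-3-iodoacryloyl chloride
Product: 7 N1-[(E)-3-iodoacryloyl]-(R)-3-acetyl-5-isobutyltetramic acid [(5R)-3-acetyl-4-hydroxy-1-[(2E)-3-iodoprop-2-enoyl]-5-(2-methylpropyl)-1,5-dihydro-2H-pyrrol-2-one], via dilithio tetramate 6 (not isolated)
Conditions: n-BuLi (2.05 equiv), THF, −78 °C; then 5 (1.1 equiv), −78 to −30 °C; 1 M HCl
Reagents that add atoms: none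
Why: Two equivalents of n-BuLi remove first the acidic enol proton and then N1–H, and in the resulting dianion the amide nitrogen is by far the most nucleophilic site, so the acid chloride should be attacked at nitrogen (N-acylation of a lactam anion by nucleophilic acyl substitution) while the product stays shielded as its unreactive tetramate anion until the acidic work-up and C5 is not deprotonated at −78 °C.

Step 5
Reactants: 7 N1-[(E)-3-iodoacryloyl]-(R)-3-acetyl-5-isobutyltetramic acid; 8 1-iodononane
Product: 11 Reutericyclin C [(5R)-3-acetyl-1-[(2E)-dodec-2-enoyl]-4-hydroxy-5-(2-methylpropyl)-1,5-dihydro-2H-pyrrol-2-one], via nonylzinc iodide 9 (not isolated), via iodozinc tetramate 10 (not isolated)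
Conditions: 8, Zn dust, LiCl, THF, 40 °C; then the solution of 9 (2.5 equiv) added to 7, PdCl2(dppf) (5 mol %; dppf = 1,1'-bis(diphenylphosphino)ferrocene), THF/NMP, 0 °C to rt; 1 M HCl
Reagents that add atoms: none
Why: Negishi cross-coupling: the first equivalent of 9 only deprotonates the acidic C4 enol of 7 and gives the iodozinc tetramate 10, an in-flask protection that ties up the chelating tricarbonyl, after which zerovalent palladium (formed from PdCl2(dppf) by reduction with 9) adds oxidatively and with retention into the C3'–I bond, the nonyl group passes from zinc to divalent palladium, and reductive elimination forms C3'–C4'. The closest known reaction type is the palladium-catalysed coupling of primary alkylzinc halides with (E)-3-iodoacrylates and (E)-β-iodoenones, which runs at room temperature with retention of the alkene geometry. No ring is closed and no stereocentre is created; the E-geometry of C2'=C3' is carried over from 7, and C5 is untouched because no base stronger than the organozinc is present. The step needs chemoselectivity for oxidative addition at C3'–I over 1,4-addition to the acrylimide, over attack at the labile N1-acyl carbonyl and over β-hydride elimination of the nonylpalladium intermediate. The first two should be secured by the low nucleophilicity of alkylzinc iodides and the very high rate of oxidative addition at the electron-poor C3'–I bond, the last by the wide bite angle of dppf, which speeds reductive elimination.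

Compound list
1 | methyl D-leucinate hydrochloride [methyl (2R)-2-amino-4-methylpentanoate hydrochloride] | CC(C)C[C@@H](N)C(=O)OC.Cl | starting material
2 | methyl N-(3-oxobutanoyl)-D-leucinate [methyl (2R)-4-methyl-2-(3-oxobutanamido)pentanoate] | CC(=O)CC(=O)N[C@H](CC(C)C)C(=O)OC | intermediate
3 | (R)-3-acetyl-5-isobutyltetramic acid [(5R)-3-acetyl-4-hydroxy-5-(2-methylpropyl)-1,5-dihydro-2H-pyrrol-2-one] | CC(=O)C1=C(O)[C@@H](CC(C)C)NC1=O | intermediate
4 | (E)-3-iodoacrylic acid [(2E)-3-iodoprop-2-enoic acid] | OC(=O)/C=C/I | starting material
5 | (E)-3-iodoacryloyl chloride | ClC(=O)/C=C/I | intermediate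
6 | dilithio tetramate (N1,O4-dilithium salt of 3, 5R) | CC(=O)C1=C([O-])[C@@H](CC(C)C)[N-]C1=O.[Li+].[Li+] | intermediate (not isolated)
7 | N1-[(E)-3-iodoacryloyl]-(R)-3-acetyl-5-isobutyltetramic acid [(5R)-3-acetyl-4-hydroxy-1-[(2E)-3-iodoprop-2-enoyl]-5-(2-methylpropyl)-1,5-dihydro-2H-pyrrol-2-one] | I/C=C/C(=O)N1C(=O)C(C(C)=O)=C(O)[C@H]1CC(C)C | intermediate
8 | 1-iodononane | CCCCCCCCCI | starting material
9 | nonylzinc iodide | CCCCCCCCC[Zn]I | intermediate (not isolated)
10 | iodozinc tetramate (O4-iodozinc enolate of 7, 5R, 2'E) | I/C=C/C(=O)N1C(=O)C(C(C)=O)=C(O[Zn]I)[C@H]1CC(C)C | intermediate (not isolated)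
11 | Reutericyclin C [(5R)-3-acetyl-1-[(2E)-dodec-2-enoyl]-4-hydroxy-5-(2-methylpropyl)-1,5-dihydro-2H-pyrrol-2-one] | CCCCCCCCC/C=C/C(=O)N1C(=O)C(C(C)=O)=C(O)[C@H]1CC(C)C | target

Total step count: 5
Longest linear sequence: 4 steps (steps 1, 2, 4 and 5, from 1); step 3 is a one-step side branch.

Steps most likely to fail

Step 5 (key step). After the first equivalent of 9 has been used up by the enol, the zinc-bound tricarbonyl may still bind palladium and slow the transmetalation, so that reduction of the C3'–I bond or breakdown of the N1-acyl imide takes over. The fallback makes the same C3'–C4' bond by the same kind of coupling one stage earlier, on a substrate that carries nothing but a carboxylate. It sets out from 4: an excess of 9 (3 equiv) first forms iodozinc (E)-3-iodoacrylate F1 and then, with PdCl2(dppf) in THF/NMP at rt and acidic work-up, should give (E)-dodec-2-enoic acid F2. Oxalyl chloride and a catalytic amount of DMF turn F2 into (E)-dodec-2-enoyl chloride F3. F3 is added at −78 °C to the dilithio tetramate 6, made from 3 and n-BuLi as in step 4, and acidic work-up should give 11, where the fallback rejoins the route.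

Step 4. Metalation may go beyond the dianion (deprotonation at C5 and loss of configuration), acylation may occur at an enolate oxygen in place of N1, or the nitrogen anion may add at C3' of 5 with loss of iodide. The fallback masks the tricarbonyl so that a single, mild deprotonation suffices. It sets out from 3: BF3·OEt2 in CH2Cl2 at rt should convert 3 into the N1-unsubstituted difluoroboron chelate F4, a neutral compound whose only acidic site is N1–H. LiN(SiMe3)2 (1.0 equiv, THF, −78 °C) then gives the N1-lithio difluoroboron chelate F5, which is acylated by 5 to the N1-[(E)-3-iodoacryloyl] difluoroboron chelate F6. Brief warming of F6 in methanol removes the BF2 group and returns the route to 7.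

Step 2. Reversible enolisation at C5 under the alkoxide, before or after ring closure, may erode the enantiomeric purity brought in from D-leucine. The fallback restores the purity after the cyclisation instead of protecting it during the cyclisation. It sets out from 3 of lowered optical purity: 3 is a strong acid and is converted with (S)-1-phenylethylamine in ethanol or ethyl acetate into the (S)-1-phenylethylammonium tetramate F7, which is separated from its diastereomer by fractional crystallisation. Partition of F7 between ethyl acetate and 1 M HCl returns 3, where the route continues.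

Further compounds
F1 | step 5 | iodozinc (E)-3-iodoacrylate | I/C=C/C(=O)O[Zn]I
F2 | step 5 | (E)-dodec-2-enoic acid | CCCCCCCCC/C=C/C(=O)O
F3 | step 5 | (E)-dodec-2-enoyl chloride | CCCCCCCCC/C=C/C(=O)Cl
F4 | step 4 | N1-unsubstituted difluoroboron chelate (difluoroboron chelate of 3, 5R) | CC1=[O+][B-](F)(F)OC2=C1C(=O)N[C@@H]2CC(C)C
F5 | step 4 | N1-lithio difluoroboron chelate (lithium salt of F4, 5R) | CC1=[O+][B-](F)(F)OC2=C1C(=O)[N-][C@@H]2CC(C)C.[Li+]
F6 | step 4 | N1-[(E)-3-iodoacryloyl] difluoroboron chelate (difluoroboron chelate of 7, 5R) | CC1=[O+][B-](F)(F)OC2=C1C(=O)N(C(=O)/C=C/I)[C@@H]2CC(C)C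
F7 | step 2 | (S)-1-phenylethylammonium tetramate (salt of 3 with (S)-1-phenylethylamine) | CC(=O)C1=C([O-])[C@@H](CC(C)C)NC1=O.C[C@H]([NH3+])c1ccccc1
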